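**Plan**

- Cuts, in retrosynthetic order: the C9″–O p-coumarate ester; then C4a–C5 and O1–C2 of the flavone, which unfold rings A and C into a 4-hydroxy-2-pyranone joined to ring B through CH2–C(=O)–C≡C; then the CH2–C(=O) bond (pyranone dianion plus alkynyl Weinreb amide) and the two bonds at the alkyne termini; last C7″–C8″ (aldol) and the O–C8″ ether (phenol alkylation).
- Enabling feature: ring A carries oxygen on C5, C7 and C8a, each separated by one carbon, and C4a bears the acyl carbon C4. C5 to C8a together with C4, C3 and C2 are therefore one chain of alternating carbonyl-level carbons, which a pyranone can mask and a base can fold.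
- Forward order: ring B enters as 4-bromo-2,6-dimethoxyphenol and first receives the side chain (ether, then aldol with silylated vanillin). The bromide becomes an alkyne and then an alkynyl amide, which acylates the pyranone. Rings A and C are closed together, and the p-coumarate is attached last.
- Stereochemistry: the (R)-4-benzyloxazolidinone boron syn-aldol sets C8″ and gives the threo (7″S,8″S) pair. A Mitsunobu inversion at benzylic C7″ then gives the erythro (7″R,8″S) pair of the target. The E-alkene comes in with p-coumaric acid.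

Key step: step 13

Remark: the target SMILES is read as (7″R,8″S), the erythro series; C7″ is the benzylic carbinol carbon, C8″ the aryloxy carbon and C9″ the CH2O carbon. TBS = tert-butyldimethylsilyl, TIPS = triisopropylsilyl. ArB = 4-{[(1R,2S)-1,3-bis(tert-butyldimethylsilyloxy)-1-(3-methoxy-4-triisopropylsilyloxyphenyl)propan-2-yl]oxy}-3,5-dimethoxyphenyl, that is ring B with its fully silylated side chain.

**Route**

Step 1
Reactants: 1 vanillin
Product: 2 3-methoxy-4-(triisopropylsilyloxy)benzaldehyde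
Conditions: TIPSCl, imidazole, DMF, rt
Reagents that add atoms: triisopropylsilyl chloride, CC(C)[Si](Cl)(C(C)C)C(C)C
Why: Imidazole-promoted O-silylation of a phenol; the bulky aryl silyl ether is chosen because it has to outlast carbonate and alkoxide in methanol in steps 9 and 13.

Step 2
Reactants: 3 (R)-4-benzyloxazolidin-2-one
Product: 5 (R)-4-benzyl-3-(bromoacetyl)oxazolidin-2-one, via lithium oxazolidinide 4 (not isolated)
Conditions: n-BuLi, THF, −78 °C; BrCH2COBr, −78 → 0 °C
Reagents that add atoms: bromoacetyl bromide, BrCC(Br)=O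
Why: N-acylation of a lithiated Evans auxiliary by an acid bromide, whose acyl carbon is far more electrophilic than the CH2Br carbon, so the alkyl bromide is kept.

Step 3
Reactants: 6 4-bromo-2,6-dimethoxyphenol; 5 (R)-4-benzyl-3-(bromoacetyl)oxazolidin-2-one
Product: 7 (R)-4-benzyl-3-[2-(4-bromo-2,6-dimethoxyphenoxy)acetyl]oxazolidin-2-one
Conditions: K2CO3, acetone, rt
Reagents that add atoms: none
Why: Williamson ether synthesis, in which the phenoxide displaces the activated α-bromide of the imide by SN2 at room temperature, where the imide carbonyls are not attacked.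

Step 4
Reactants: 7 (R)-4-benzyl-3-[2-(4-bromo-2,6-dimethoxyphenoxy)acetyl]oxazolidin-2-one; 2 3-methoxy-4-(triisopropylsilyloxy)benzaldehyde
Product: 9 (R)-4-benzyl-3-[(2R,3S)-2-(4-bromo-2,6-dimethoxyphenoxy)-3-hydroxy-3-(3-methoxy-4-triisopropylsilyloxyphenyl)propanoyl]oxazolidin-2-one, via boron enolate 8 (not isolated)
Conditions: Bu2BOTf, i-Pr2NEt, CH2Cl2, −78 → 0 °C; 2, −78 → 0 °C; H2O2, pH 7 buffer, MeOH, 0 °C
Reagents that add atoms: none
Why: Evans boron syn-aldol, in which the (Z)-dibutylboron enolate reacts through a chair Zimmerman–Traxler transition state on the face away from the benzyl group of the (R)-auxiliary; this sets C8″ in its final spatial arrangement (2R in the imide, S once C9″ is reduced) and C7″ as the S-carbinol, the epimer that step 8 inverts.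

Step 5
Reactants: 9 syn-aldol adduct
Product: 10 (1S,2S)-2-(4-bromo-2,6-dimethoxyphenoxy)-1-[3-methoxy-4-(triisopropylsilyloxy)phenyl]propane-1,3-diol
Conditions: NaBH4, THF/H2O (4:1), 0 °C → rt
Reagents that add atoms: none
Why: Reductive cleavage of the N-acyl oxazolidinone by borohydride in wet THF gives the primary alcohol without touching either stereocentre and returns the auxiliary.

Step 6
Reactants: 10 threo diol
Product: 11 (1S,2S)-2-(4-bromo-2,6-dimethoxyphenoxy)-3-(tert-butyldimethylsilyloxy)-1-[3-methoxy-4-(triisopropylsilyloxy)phenyl]propan-1-ol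
Conditions: TBSCl (1.05 equiv), imidazole, CH2Cl2, 0 °C
Reagents that add atoms: tert-butyldimethylsilyl chloride, CC(C)(C)[Si](C)(C)Cl
Why: Selective silylation of the primary hydroxyl, which reacts much faster than the hindered secondary benzylic one.

Step 7
Reactants: 11 primary silyl ether
Product: 12 (1S,2S)-3-(tert-butyldimethylsilyloxy)-2-[2,6-dimethoxy-4-(trimethylsilylethynyl)phenoxy]-1-[3-methoxy-4-(triisopropylsilyloxy)phenyl]propan-1-ol
Conditions: HC≡CSiMe3, PdCl2(PhCN)2 (3 mol %), [HP(t-Bu)3]BF4 (6 mol %), CuI (2 mol %), i-Pr2NH, dioxane, rt → 40 °C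
Reagents that add atoms: ethynyltrimethylsilane, C#C[Si](C)(C)C
Why: Sonogashira coupling, for which the electron-rich but unhindered aryl bromide needs the bulky, electron-rich tri-tert-butylphosphine on zerovalent palladium for oxidative addition, and which tolerates the free secondary alcohol.

Step 8
Reactants: 12 threo alkynylsilane alcohol
Product: 13 (1R,2S)-3-(tert-butyldimethylsilyloxy)-2-[2,6-dimethoxy-4-(trimethylsilylethynyl)phenoxy]-1-[3-methoxy-4-(triisopropylsilyloxy)phenyl]propyl 4-nitrobenzoate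
Conditions: 4-O2NC6H4CO2H, PPh3, DIAD, toluene, 0 °C → rt
Reagents that add atoms: 4-nitrobenzoic acid, O=C(O)c1ccc(cc1)[N+](=O)[O-]
Why: Mitsunobu inversion, in which SN2 displacement of the benzylic oxyphosphonium ion by the acidic carboxylate turns (7″S) into (7″R) and so converts the threo pair into the erythro (7″R,8″S) pair of the target, a conversion known for 1-aryl-2-aryloxypropane-1,3-diol derivatives.

Step 9
Reactants: 13 inverted 4-nitrobenzoate
Product: 14 (1R,2S)-3-(tert-butyldimethylsilyloxy)-2-(4-ethynyl-2,6-dimethoxyphenoxy)-1-[3-methoxy-4-(triisopropylsilyloxy)phenyl]propan-1-ol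
Conditions: K2CO3 (0.3 equiv), MeOH/THF, 0 °C → rt
Reagents that add atoms: none
Why: Base-catalysed transesterification with acyl–oxygen cleavage (so C7″ keeps its configuration) removes the 4-nitrobenzoate, the same methoxide cleaves the alkynyl C–Si bond, and the hindered aryl triisopropylsilyl ether should be left.

Step 10
Reactants: 14 erythro alkynyl alcohol
Product: 15 ethynyl-ArB, that is (1R,2S)-1,3-bis(tert-butyldimethylsilyloxy)-2-(4-ethynyl-2,6-dimethoxyphenoxy)-1-[3-methoxy-4-(triisopropylsilyloxy)phenyl]propane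
Conditions: TBSOTf, 2,6-lutidine, CH2Cl2, −78 → 0 °C
Reagents that add atoms: tert-butyldimethylsilyl triflate, CC(C)(C)[Si](C)(C)OS(=O)(=O)C(F)(F)F
Why: Silylation of a hindered secondary alcohol with a silyl triflate and a non-nucleophilic base, which leaves the terminal alkyne untouched.

Step 11
Reactants: 15 ethynyl-ArB
Product: 17 3-ArB-N-methoxy-N-methylprop-2-ynamide, via lithium acetylide 16 (not isolated)
Conditions: n-BuLi, THF, −78 °C; ClC(O)N(OMe)Me, −78 → 0 °C
Reagents that add atoms: N-methoxy-N-methylcarbamoyl chloride, CON(C)C(Cl)=O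
Why: Acylation of a lithium acetylide with a carbamoyl chloride, the usual one-step entry to alkynyl Weinreb amides, whose amide product is inert to the acetylide at low temperature.

Step 12
Reactants: 18 4-hydroxy-6-methyl-2H-pyran-2-one; 17 3-ArB-N-methoxy-N-methylprop-2-ynamide
Product: 20 6-(4-ArB-2-oxobut-3-yn-1-yl)-4-hydroxy-2H-pyran-2-one, via pyranone dianion 19 (not isolated)
Conditions: 18 (2.5 equiv), LiN(i-Pr)2 (5.2 equiv), THF, −78 → −20 °C; 17, −78 → −40 °C; AcOH, −78 °C
Reagents that add atoms: none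
Why: Weinreb ketone synthesis with the O,C-dianion of the pyranone, whose exocyclic methylene carbon is its most nucleophilic site (acylation of this dianion by esters is known), while the chelated tetrahedral intermediate blocks over-addition and proton transfer from the acidic product until the cold acidic quench.

Step 13
Reactants: 20 6-(4-ArB-2-oxobut-3-yn-1-yl)-4-hydroxy-2H-pyran-2-one
Product: 23 2-ArB-5,7-dihydroxy-4H-chromen-4-one, via triketo ester 21 (not isolated), via acylphloroglucinol 22 (not isolated)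
Conditions: Mg(OMe)2 (8 equiv), MeOH/THF (4:1), 65 °C; AcOH, 0 °C
Reagents that add atoms: none
Why: Proposed new method: Mg(OMe)2 should add methoxide across the ynone of 20, which turns C4 into a vinylogous ester carbon, and methanolyse the lactone to the magnesium-chelated methyl 3,5,7-trioxo ester 21; the chelated carbanion at the CH2 that becomes C4a then attacks the methyl ester and, after loss of methoxide and enolisation, gives the acylphloroglucinol 22, whose ortho phenoxide adds to C2 and expels methoxide to give the flavone. The closest known reactions are the Mg(OMe)2-induced Claisen cyclisation of 6-(2-oxoalkyl)-4-hydroxy-2-pyranones and 3,5,7-triketo esters to acylphloroglucinols and the base- or amine-induced cyclisation of 2-hydroxyaryl ynones to flavones; running both on an alkynyl ketone in one flask is the unproven part. Ring A closes by a 6-(enolendo)-exo-trig Claisen (Dieckmann-type) condensation that forms C4a–C5, and ring C by a 6-endo-trig oxa-Michael addition–elimination that forms O1–C2. No stereocentre is formed, and C7″ and C8″ have no acidic hydrogen next to a carbonyl, so the basic medium should leave them alone. The step needs Claisen folding to beat aldol folding to a resorcylate and six-ring closure to beat five-ring (aurone) closure: magnesium chelation of the 3,5-dicarbonyl unit together with the deactivated vinylogous ester at C4 should secure the first, and the methoxy leaving group on C2, which directs the phenoxide to that carbon, the second.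

Step 14
Reactants: 23 2-ArB-5,7-dihydroxy-4H-chromen-4-one
Product: 24 2-ArB-5-hydroxy-7-(triisopropylsilyloxy)-4H-chromen-4-one
Conditions: TIPSCl (1.5 equiv), imidazole, DMF, 0 °C → rt
Reagents that add atoms: triisopropylsilyl chloride, CC(C)[Si](Cl)(C(C)C)C(C)C
Why: Phenol silylation that is selective for the acidic, unchelated 7-hydroxyl because the 5-hydroxyl is held in a hydrogen bond to the C4 carbonyl, which removes the only acidic phenol before the late esterification.

Step 15
Reactants: 24 2-ArB-5-hydroxy-7-(triisopropylsilyloxy)-4H-chromen-4-one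
Product: 25 2-(4-{[(1R,2S)-1-(tert-butyldimethylsilyloxy)-3-hydroxy-1-(3-methoxy-4-triisopropylsilyloxyphenyl)propan-2-yl]oxy}-3,5-dimethoxyphenyl)-5-hydroxy-7-(triisopropylsilyloxy)-4H-chromen-4-one
Conditions: CSA (0.2 equiv), MeOH/CH2Cl2 (1:1), 0 °C
Reagents that add atoms: none
Why: Acid-catalysed methanolysis cleaves a primary alkyl tert-butyldimethylsilyl ether much faster than the hindered secondary one and leaves the acid-stable aryl silyl ethers.

Step 16
Reactants: 25 primary alcohol; 26 p-coumaric acid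
Product: 27 (2S,3R)-3-(tert-butyldimethylsilyloxy)-2-[4-(5-hydroxy-4-oxo-7-triisopropylsilyloxy-4H-chromen-2-yl)-2,6-dimethoxyphenoxy]-3-(3-methoxy-4-triisopropylsilyloxyphenyl)propyl (E)-3-(4-hydroxyphenyl)prop-2-enoate
Conditions: PPh3, DIAD, THF, 0 °C → rt
Reagents that add atoms: none
Why: Mitsunobu esterification, in which the carboxylic acid is by far the most acidic partner, so the carboxylate displaces the primary oxyphosphonium ion while the phenol of the acid and the chelated 5-hydroxyl stay free, the chemoselectivity known for phenolic acids.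

Step 17
Reactants: 27 silylated p-coumarate
Product: 28 target, (2S,3R)-2-[4-(5,7-dihydroxy-4-oxo-4H-chromen-2-yl)-2,6-dimethoxyphenoxy]-3-hydroxy-3-(4-hydroxy-3-methoxyphenyl)propyl (E)-3-(4-hydroxyphenyl)prop-2-enoate
Conditions: Bu4NF/AcOH (1:1, excess), THF, 0 °C → rt
Reagents that add atoms: none
Why: Fluoride desilylation buffered with acetic acid should remove both aryl triisopropylsilyl ethers and the benzylic tert-butyldimethylsilyl ether without hydrolysing or shifting the cinnamate ester.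

**Compound list**

1 | vanillin | COc1cc(C=O)ccc1O | starting material
2 | 3-methoxy-4-(triisopropylsilyloxy)benzaldehyde | COc1cc(C=O)ccc1O[Si](C(C)C)(C(C)C)C(C)C | intermediate
3 | (R)-4-benzyloxazolidin-2-one | O=C1N[C@H](Cc2ccccc2)CO1 | starting material
4 | lithium (R)-4-benzyl-2-oxooxazolidin-3-ide | [Li+].O=C1[N-][C@H](Cc2ccccc2)CO1 | intermediate (not isolated)
5 | (R)-4-benzyl-3-(bromoacetyl)oxazolidin-2-one | O=C(CBr)N1[C@H](Cc2ccccc2)COC1=O | intermediate
6 | 4-bromo-2,6-dimethoxyphenol | COc1cc(Br)cc(OC)c1O | starting material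
7 | (R)-4-benzyl-3-[2-(4-bromo-2,6-dimethoxyphenoxy)acetyl]oxazolidin-2-one | O=C(COc1c(OC)cc(Br)cc1OC)N1[C@H](Cc2ccccc2)COC1=O | intermediate
8 | (Z)-dibutylboron enolate of 7 | CCCCB(CCCC)O/C(=C\Oc1c(OC)cc(Br)cc1OC)N1[C@H](Cc2ccccc2)COC1=O | intermediate (not isolated)
9 | (R)-4-benzyl-3-[(2R,3S)-2-(4-bromo-2,6-dimethoxyphenoxy)-3-hydroxy-3-(3-methoxy-4-triisopropylsilyloxyphenyl)propanoyl]oxazolidin-2-one | COc1cc([C@H](O)[C@H](C(=O)N2[C@H](Cc3ccccc3)COC2=O)Oc2c(OC)cc(Br)cc2OC)ccc1O[Si](C(C)C)(C(C)C)C(C)C | intermediate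
10 | (1S,2S)-2-(4-bromo-2,6-dimethoxyphenoxy)-1-[3-methoxy-4-(triisopropylsilyloxy)phenyl]propane-1,3-diol | COc1cc([C@H](O)[C@H](CO)Oc2c(OC)cc(Br)cc2OC)ccc1O[Si](C(C)C)(C(C)C)C(C)C | intermediate
11 | (1S,2S)-2-(4-bromo-2,6-dimethoxyphenoxy)-3-(tert-butyldimethylsilyloxy)-1-[3-methoxy-4-(triisopropylsilyloxy)phenyl]propan-1-ol | COc1cc([C@H](O)[C@H](CO[Si](C)(C)C(C)(C)C)Oc2c(OC)cc(Br)cc2OC)ccc1O[Si](C(C)C)(C(C)C)C(C)C | intermediate
12 | (1S,2S)-3-(tert-butyldimethylsilyloxy)-2-[2,6-dimethoxy-4-(trimethylsilylethynyl)phenoxy]-1-[3-methoxy-4-(triisopropylsilyloxy)phenyl]propan-1-ol | COc1cc([C@H](O)[C@H](CO[Si](C)(C)C(C)(C)C)Oc2c(OC)cc(C#C[Si](C)(C)C)cc2OC)ccc1O[Si](C(C)C)(C(C)C)C(C)C | intermediate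
13 | (1R,2S)-3-(tert-butyldimethylsilyloxy)-2-[2,6-dimethoxy-4-(trimethylsilylethynyl)phenoxy]-1-[3-methoxy-4-(triisopropylsilyloxy)phenyl]propyl 4-nitrobenzoate | COc1cc([C@@H](OC(=O)c2ccc(cc2)[N+](=O)[O-])[C@H](CO[Si](C)(C)C(C)(C)C)Oc2c(OC)cc(C#C[Si](C)(C)C)cc2OC)ccc1O[Si](C(C)C)(C(C)C)C(C)C | intermediate
14 | (1R,2S)-3-(tert-butyldimethylsilyloxy)-2-(4-ethynyl-2,6-dimethoxyphenoxy)-1-[3-methoxy-4-(triisopropylsilyloxy)phenyl]propan-1-ol | COc1cc([C@@H](O)[C@H](CO[Si](C)(C)C(C)(C)C)Oc2c(OC)cc(C#C)cc2OC)ccc1O[Si](C(C)C)(C(C)C)C(C)C | intermediate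
15 | ethynyl-ArB, (1R,2S)-1,3-bis(tert-butyldimethylsilyloxy)-2-(4-ethynyl-2,6-dimethoxyphenoxy)-1-[3-methoxy-4-(triisopropylsilyloxy)phenyl]propane | COc1cc([C@@H](O[Si](C)(C)C(C)(C)C)[C@H](CO[Si](C)(C)C(C)(C)C)Oc2c(OC)cc(C#C)cc2OC)ccc1O[Si](C(C)C)(C(C)C)C(C)C | intermediate
16 | lithium acetylide of 15 | COc1cc([C@@H](O[Si](C)(C)C(C)(C)C)[C@H](CO[Si](C)(C)C(C)(C)C)Oc2c(OC)cc(C#C[Li])cc2OC)ccc1O[Si](C(C)C)(C(C)C)C(C)C | intermediate (not isolated)
17 | 3-ArB-N-methoxy-N-methylprop-2-ynamide | COc1cc([C@@H](O[Si](C)(C)C(C)(C)C)[C@H](CO[Si](C)(C)C(C)(C)C)Oc2c(OC)cc(C#CC(=O)N(C)OC)cc2OC)ccc1O[Si](C(C)C)(C(C)C)C(C)C | intermediate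
18 | 4-hydroxy-6-methyl-2H-pyran-2-one | Cc1cc(O)cc(=O)o1 | starting material
19 | dilithium salt of 18 deprotonated at the 4-hydroxyl and the 6-methyl group | [Li+].[Li+].[CH2-]c1cc([O-])cc(=O)o1 | intermediate (not isolated)
20 | 6-(4-ArB-2-oxobut-3-yn-1-yl)-4-hydroxy-2H-pyran-2-one | COc1cc([C@@H](O[Si](C)(C)C(C)(C)C)[C@H](CO[Si](C)(C)C(C)(C)C)Oc2c(OC)cc(C#CC(=O)Cc3cc(O)cc(=O)o3)cc2OC)ccc1O[Si](C(C)C)(C(C)C)C(C)C | intermediate
21 | methyl (Z)-9-ArB-9-methoxy-3,5,7-trioxonon-8-enoate, present as its magnesium chelate; Z from anti addition, either geometry serves | COc1cc([C@@H](O[Si](C)(C)C(C)(C)C)[C@H](CO[Si](C)(C)C(C)(C)C)Oc2c(OC)cc(/C(OC)=C/C(=O)CC(=O)CC(=O)CC(=O)OC)cc2OC)ccc1O[Si](C(C)C)(C(C)C)C(C)C | intermediate (not isolated)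
22 | (Z)-3-ArB-3-methoxy-1-(2,4,6-trihydroxyphenyl)prop-2-en-1-one | COc1cc([C@@H](O[Si](C)(C)C(C)(C)C)[C@H](CO[Si](C)(C)C(C)(C)C)Oc2c(OC)cc(/C(OC)=C/C(=O)c3c(O)cc(O)cc3O)cc2OC)ccc1O[Si](C(C)C)(C(C)C)C(C)C | intermediate (not isolated)
23 | 2-ArB-5,7-dihydroxy-4H-chromen-4-one | COc1cc([C@@H](O[Si](C)(C)C(C)(C)C)[C@H](CO[Si](C)(C)C(C)(C)C)Oc2c(OC)cc(-c3cc(=O)c4c(O)cc(O)cc4o3)cc2OC)ccc1O[Si](C(C)C)(C(C)C)C(C)C | intermediate
24 | 2-ArB-5-hydroxy-7-(triisopropylsilyloxy)-4H-chromen-4-one | COc1cc([C@@H](O[Si](C)(C)C(C)(C)C)[C@H](CO[Si](C)(C)C(C)(C)C)Oc2c(OC)cc(-c3cc(=O)c4c(O)cc(O[Si](C(C)C)(C(C)C)C(C)C)cc4o3)cc2OC)ccc1O[Si](C(C)C)(C(C)C)C(C)C | intermediate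
25 | 2-(4-{[(1R,2S)-1-(tert-butyldimethylsilyloxy)-3-hydroxy-1-(3-methoxy-4-triisopropylsilyloxyphenyl)propan-2-yl]oxy}-3,5-dimethoxyphenyl)-5-hydroxy-7-(triisopropylsilyloxy)-4H-chromen-4-one | COc1cc([C@@H](O[Si](C)(C)C(C)(C)C)[C@H](CO)Oc2c(OC)cc(-c3cc(=O)c4c(O)cc(O[Si](C(C)C)(C(C)C)C(C)C)cc4o3)cc2OC)ccc1O[Si](C(C)C)(C(C)C)C(C)C | intermediate
26 | p-coumaric acid, (E)-3-(4-hydroxyphenyl)prop-2-enoic acid | O=C(O)/C=C/c1ccc(O)cc1 | starting material
27 | (2S,3R)-3-(tert-butyldimethylsilyloxy)-2-[4-(5-hydroxy-4-oxo-7-triisopropylsilyloxy-4H-chromen-2-yl)-2,6-dimethoxyphenoxy]-3-(3-methoxy-4-triisopropylsilyloxyphenyl)propyl (E)-3-(4-hydroxyphenyl)prop-2-enoate | COc1cc([C@@H](O[Si](C)(C)C(C)(C)C)[C@H](COC(=O)/C=C/c2ccc(O)cc2)Oc2c(OC)cc(-c3cc(=O)c4c(O)cc(O[Si](C(C)C)(C(C)C)C(C)C)cc4o3)cc2OC)ccc1O[Si](C(C)C)(C(C)C)C(C)C | intermediate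
28 | (2S,3R)-2-[4-(5,7-dihydroxy-4-oxo-4H-chromen-2-yl)-2,6-dimethoxyphenoxy]-3-hydroxy-3-(4-hydroxy-3-methoxyphenyl)propyl (E)-3-(4-hydroxyphenyl)prop-2-enoate | COc1cc([C@@H](O)[C@H](COC(=O)/C=C/c2ccc(O)cc2)Oc2c(OC)cc(-c3cc(=O)c4c(O)cc(O)cc4o3)cc2OC)ccc1O | target

**Step count**

Total: 17 steps. Longest linear sequence: 16 steps (steps 2 to 17, counted from 3); 15 steps counted from 6 or from 1.

**Steps most likely to fail**

1. Step 13 (proposed new method). The opened chain may fold by aldol attack of the ester-side methylene on the C4 carbonyl and give a resorcylate. The enolate oxygen on the carbon that becomes C8a may close onto C2 before the Claisen step and give a 2-aryl-4-pyranone that does not fold further. The pyranone anion may resist methanolysis. The aryl silyl ether may be partly cleaved by methoxide; this last loss would be repaired in step 14, which uses the same silyl chloride. Fallback with known chemistry, setting out from 15 and returning at 23: commercial 3,5-bis(benzyloxy)phenol would be iodinated with N-iodosuccinimide to 3,5-bis(benzyloxy)-2-iodophenol F1. A palladium-catalysed carbonylative annulation of F1 with alkyne 15 (PdCl2(dppf), CO, Et2NH, 60–100 °C) would then build rings A and C around the alkyne: acyl–alkynyl coupling, then amine-mediated 6-endo closure, giving 2-ArB-5,7-bis(benzyloxy)-4H-chromen-4-one F2. Hydrogenolysis (H2, Pd/C, EtOAc, rt) would free both phenols and give 23.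

2. Step 12. The dienolate, or the N,O-dimethylhydroxylamine set free on work-up, may add to the triple bond in conjugate fashion, and the enolisable ynone may degrade on isolation. Fallback, setting out from 15 and returning at 20: acetylide 16 would be quenched with DMF to give 3-ArB-prop-2-ynal F3. Dianion 19 adds to aldehydes at the carbonyl carbon only and would give 6-(4-ArB-2-hydroxybut-3-yn-1-yl)-4-hydroxy-2H-pyran-2-one F4 as a mixture of carbinol epimers. Oxidation of the propargylic alcohol with Dess–Martin periodinane (CH2Cl2, NaHCO3, 0 °C) would give 20.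

3. Step 8. The electron-rich benzylic oxyphosphonium ion may ionise, which erodes the inversion, or may eliminate toward the enol ether. Fallback, setting out from 12 and returning at 14: oxidation with buffered Dess–Martin periodinane would give (S)-3-(tert-butyldimethylsilyloxy)-2-[2,6-dimethoxy-4-(trimethylsilylethynyl)phenoxy]-1-[3-methoxy-4-(triisopropylsilyloxy)phenyl]propan-1-one F5. Chelation-controlled reduction with Zn(BH4)2 (Et2O, −20 °C), with hydride delivered to the zinc chelate of the carbonyl and aryloxy oxygens from the side of the C8″ hydrogen, would give the erythro alcohol (1R,2S)-3-(tert-butyldimethylsilyloxy)-2-[2,6-dimethoxy-4-(trimethylsilylethynyl)phenoxy]-1-[3-methoxy-4-(triisopropylsilyloxy)phenyl]propan-1-ol F6. K2CO3 in MeOH would then cleave the alkynylsilane and give 14.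

**Further compounds**

F1 | step 13 | 3,5-bis(benzyloxy)-2-iodophenol | Oc1cc(OCc2ccccc2)cc(OCc2ccccc2)c1I
F2 | step 13 | 2-ArB-5,7-bis(benzyloxy)-4H-chromen-4-one | COc1cc([C@@H](O[Si](C)(C)C(C)(C)C)[C@H](CO[Si](C)(C)C(C)(C)C)Oc2c(OC)cc(-c3cc(=O)c4c(OCc5ccccc5)cc(OCc5ccccc5)cc4o3)cc2OC)ccc1O[Si](C(C)C)(C(C)C)C(C)C
F3 | step 12 | 3-ArB-prop-2-ynal | COc1cc([C@@H](O[Si](C)(C)C(C)(C)C)[C@H](CO[Si](C)(C)C(C)(C)C)Oc2c(OC)cc(C#CC=O)cc2OC)ccc1O[Si](C(C)C)(C(C)C)C(C)C
F4 | step 12 | 6-(4-ArB-2-hydroxybut-3-yn-1-yl)-4-hydroxy-2H-pyran-2-one, both carbinol epimers | COc1cc([C@@H](O[Si](C)(C)C(C)(C)C)[C@H](CO[Si](C)(C)C(C)(C)C)Oc2c(OC)cc(C#CC(O)Cc3cc(O)cc(=O)o3)cc2OC)ccc1O[Si](C(C)C)(C(C)C)C(C)C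
F5 | step 8 | (S)-3-(tert-butyldimethylsilyloxy)-2-[2,6-dimethoxy-4-(trimethylsilylethynyl)phenoxy]-1-[3-methoxy-4-(triisopropylsilyloxy)phenyl]propan-1-one | COc1cc(C(=O)[C@H](CO[Si](C)(C)C(C)(C)C)Oc2c(OC)cc(C#C[Si](C)(C)C)cc2OC)ccc1O[Si](C(C)C)(C(C)C)C(C)C
F6 | step 8 | (1R,2S)-3-(tert-butyldimethylsilyloxy)-2-[2,6-dimethoxy-4-(trimethylsilylethynyl)phenoxy]-1-[3-methoxy-4-(triisopropylsilyloxy)phenyl]propan-1-ol | COc1cc([C@@H](O)[C@H](CO[Si](C)(C)C(C)(C)C)Oc2c(OC)cc(C#C[Si](C)(C)C)cc2OC)ccc1O[Si](C(C)C)(C(C)C)C(C)C
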